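1. I started from 181 turnovers, my turnover capacity: product at the plateau per catalyst charged, the turnover number of the south-west run, read from its last reading of 35.2%.

| flask | starting material | coupling partner | free catalyst | remark |
|---|---|---|---|---|
| south-west | 20 mM | 50 mM | 39 µM | run made earlier |
| south | 20 mM | 50 mM | 62 µM | run made earlier |
| north-west | 20 mM | 75 mM | 28 µM | run made earlier |
| flask | 20 mM | 50.0 mM | 28 µM |  |

- south-west (time / d: product / %): 2.08: 18.3; 5.00: 34.3; 10.0: 33.6; 15.0: 35.2
- south (time / d: product / %): 4.00: 49.1; 8.00: 56.2; 12.0: 55.4; 15.0: 56.5
- north-west (time / d: product / %): 2.08: 17.8; 5.00: 27.4; 10.0: 30.5; 15.0: 30.6

(standard deviation of a reading: 1 percentage point)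

- what has left starting material counts as converted, also if it is not yet product

* apparent order in coupling partner when 50% of the starting material are converted (percent change of the rate of making product for one percent more coupling partner charged)

2. The south run had more catalyst but gave about the same capacity, 182, so between these two runs, at this charge of coupling partner, the plateau followed the catalyst charged.

3. The second amount was the capacity of the north-west run, 219, which was higher with 1.50 times the coupling partner. I assumed that catalyst loss did not depend on the coupling partner. These two amounts came from runs at 39 µM and 28 µM of catalyst and from whole-run plateaus, not from rates at the conversion asked about, so their ratio was a rough estimate of the order, resting on the agreement of capacities in step 2. My reading was 0.472.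

4. The forecast was higher, at 0.55, with a range of 0.25 to 1. It held that depletion of the coupling partner “raises the charged-basis order slightly”.

5. The flask gave 0.70.

    starting material + free catalyst → free catalyst + open intermediate (k = 780 M⁻¹ h⁻¹)
    free catalyst + open intermediate ⇌ catalyst intermediate (K = 27.0 M⁻¹, k = 46000 M⁻¹ h⁻¹)
    coupling partner + catalyst intermediate → free catalyst + product (k = 630 M⁻¹ h⁻¹)
    free catalyst → spent catalyst (k = 0.0240 h⁻¹)

6. That order stood above both the forecast and my reading. Open intermediate was being made at 2.72 times the rate it was used up, each step taken net, after 0.926 d. The flask was charged with catalyst at 0.140% of the starting material, so the capacity of 181 reckoned to 25.3% of the starting material as product; the flask held 23.3% after 15.0 d, a capacity of 167. Set against the north-west capacity of 219 at the same catalyst charge, this capacity gives a plateau order of 0.669.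

The numbers in the tables are calculated on assumed constants, noise included.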